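**Retrosynthetic overview**

- Ring numbering: C1 ketone, C2 heptenyl carbon, C3 hydroxymethyl carbon, C4 carbinol, C5 epoxide CH, C6 quaternary epoxide carbon. The strategy rests on the oxygens at C1 and C4 lying across the ring from each other, on either side of the C2=C3 alkene.
- This pattern is cut at C1–C2 and C3–C4, giving a butadiene (C1–C6–C5–C4) oxygenated at both ends and an alkyne (C2≡C3) carrying the heptenyl and a formyl group.
- The six-membered carbocycle is formed first, in the Diels–Alder step. The oxirane is formed second, on C5=C6 of the adduct and before C1 is oxidised, because a C1 ketone beside an intact C5=C6 would be the keto tautomer of a phenol.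
- The diene is the dienol acetate of an α-branched γ-silyloxy enal (Wittig, then methacrylate cross-metathesis). The ynal comes from (E)-oct-2-enal by Corey–Fuchs homologation and formylation.
- Endgame: aldehyde reduction and silylation, acetate and ester cleavage, C1 oxidation, desilylation.

Key step: step 7

The catalyst's sense of induction is not assigned in advance; it should be checked by Mosher ester analysis of the later C1 alcohol.

**Route**

Step 1
Reactants: 1 (E)-oct-2-enal
Product: 2 (E)-1,1-dibromonona-1,3-diene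
Conditions: CBr4 (2 equiv), PPh3 (4 equiv), CH2Cl2, 0 °C; pentane, filtration through silica
Reagents that add atoms: carbon tetrabromide BrC(Br)(Br)Br
Why: Corey–Fuchs (Ramirez) dibromo-olefination of the aldehyde by the ylide Ph3P=CBr2; the E-alkene of 1 is not touched.

Step 2
Reactants: 2 (E)-1,1-dibromonona-1,3-diene
Product: 4 (E)-dec-4-en-2-ynal, via lithium (E)-non-3-en-1-yn-1-ide 3 (not isolated)
Conditions: n-BuLi (2.1 equiv), THF, −78 → 0 °C; DMF (3 equiv), −78 → 0 °C; inverse quench into aq KH2PO4/Et2O, 0 °C
Reagents that add atoms: N,N-dimethylformamide CN(C)C=O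
Why: Second half of the Corey–Fuchs sequence (bromine–lithium exchange, Fritsch–Buttenberg–Wiechell shift, deprotonation) followed by formylation of the lithium acetylide with DMF, the buffered inverse quench releasing the ynal without amine addition to it.

Step 3
Reactants: 5 (but-3-en-1-yl)triphenylphosphonium bromide
Product: 7 2-(triphenylphosphoranylidene)pent-4-enal, via (but-3-en-1-ylidene)triphenylphosphorane 6 (not isolated)
Conditions: NaN(SiMe3)2 (1.05 equiv), THF, 0 °C; HCO2Et (1.5 equiv), 0 °C → rt
Reagents that add atoms: ethyl formate CCOC=O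
Why: Ylide formation and C-formylation of the non-stabilised phosphorane with a formate ester, the ethoxide released deprotonating the formylphosphonium salt to the stabilised ylide.

Step 4
Reactants: 7 2-(triphenylphosphoranylidene)pent-4-enal; 8 (tert-butyldimethylsilyloxy)acetaldehyde
Product: 9 (E)-2-allyl-4-(tert-butyldimethylsilyloxy)but-2-enal
Conditions: 8 (1.2 equiv), toluene, 90 °C
Reagents that add atoms: none
Why: Wittig olefination with a stabilised α-branched formyl ylide, which should give the E-enal (CHO trans to CH2OTBS) and should attack the more electrophilic α-silyloxy aldehyde rather than the product.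

Step 5
Reactants: 9 (E)-2-allyl-4-(tert-butyldimethylsilyloxy)but-2-enal; 10 methyl methacrylate
Product: 11 methyl (2E,5E)-5-formyl-2-methyl-7-(tert-butyldimethylsilyloxy)hepta-2,5-dienoate
Conditions: 10 (10 equiv), second-generation Hoveyda–Grubbs catalyst RuCl2(SIMes)(=CH-C6H4-2-OiPr) (5 mol %), 1,4-benzoquinone (10 mol %), CH2Cl2, 40 °C
Reagents that add atoms: none
Why: Olefin cross-metathesis of the terminal alkene with excess methacrylate should give the E-trisubstituted enoate under thermodynamic control, the trisubstituted enal alkene being inert and benzoquinone suppressing alkene migration.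

Step 6
Reactants: 11 methyl (2E,5E)-5-formyl-2-methyl-7-(tert-butyldimethylsilyloxy)hepta-2,5-dienoate
Product: 12 methyl (2E,6E)-5-[(E)-acetoxymethylidene]-7-(tert-butyldimethylsilyloxy)-2-methylhepta-2,6-dienoate, the (1E,3E)-1-acetoxy-4-silyloxybuta-1,3-diene with the side chain on the future C6
Conditions: Ac2O (3 equiv), Et3N (4 equiv), DMAP (0.2 equiv), THF, 45 °C, dark
Reagents that add atoms: acetic anhydride CC(=O)OC(C)=O
Why: Dienol acetate formation from an enal (O-acetylation with loss of a proton from C4, the only position γ to the formyl group); the s-trans conformation of the α-branched enal puts the acetoxy group trans to C5 and allylic 1,3-strain against the C6 branch turns the silyloxy group outward, so the (1E,3E)-diene should predominate.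

Step 7
Reactants: 12 the (1E,3E)-1-acetoxy-4-silyloxy diene; 4 (E)-dec-4-en-2-ynal
Product: 13 (1R,4S)-1-acetoxy-4-(tert-butyldimethylsilyloxy)-3-formyl-2-[(E)-hept-1-enyl]-6-[(E)-3-(methoxycarbonyl)but-2-enyl]cyclohexa-2,5-diene (overview numbering; OAc and OTBS cis)
Conditions: B-(o-tolyl) oxazaborolidine from α,α-diphenylprolinol (20 mol %, enantiomer chosen for the (1R,4S) configuration of the adduct), HNTf2 (18 mol %), 4 (1.0 equiv), CH2Cl2, −78 °C; 12 (1.3 equiv) added slowly; pH 7 phosphate buffer at −78 °C, cold filtration through Florisil, used at once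
Reagents that add atoms: none
Why: Coordination of the boron Lewis acid to the formyl oxygen of 4 lowers the LUMO of the conjugated alkyne π-system, and the diene adds across C2≡C3 in a concerted, asynchronous, suprafacial [4+2] cycloaddition in which the C1–C2 bond leads. The closest known reactions are oxazaborolidinium-catalysed enantioselective Diels–Alder additions to acetylenic carbonyl compounds and cycloadditions of butadienes oxygenated at both termini with such dienophiles. The six-membered carbocycle is closed intermolecularly by the two new σ-bonds C1–C2 and C3–C4, leaving the C2=C3 alkene tetrasubstituted with heptenyl and formyl in place. C1 and C4 arise cis because both oxygens are outside substituents of the (1E,3E)-diene, and their absolute configuration is set by the catalyst, which shields one face of the bound ynal and keeps the diene on the formyl-hydrogen side, away from the boron complex. The step needs C1 rather than C4 to bond to the heptenyl-bearing carbon C2: the silyloxy group on C4 is a stronger donor than the acetoxy group on C1 and the alkyl branch on C6 adds to it, so the larger HOMO coefficient sits on C1 and meets the β-carbon of the ynal. It also needs addition to C≡C rather than C=O and survival of the 1,4-diene, which the low temperature, the slight deficit of HNTf2 and the buffered quench are meant to secure.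

Step 8
Reactants: 13 the Diels–Alder adduct
Product: 14 (1S,4R,5S,6R)-1-acetoxy-4-(tert-butyldimethylsilyloxy)-5,6-epoxy-3-formyl-2-[(E)-hept-1-enyl]-6-[(E)-3-(methoxycarbonyl)but-2-enyl]cyclohex-2-ene (oxirane on the face opposite to OAc and OTBS)
Conditions: dimethyldioxirane (1.2 equiv, acetone solution), CH2Cl2, −40 → 0 °C
Reagents that add atoms: dimethyldioxirane CC1(C)OO1
Why: Electrophilic epoxidation with a dioxirane should take C5=C6, the only alkene not conjugated to a carbonyl group, from the face opposite to the cis C1-OAc and C4-OTBS groups, which sets C5 and C6 anti to the C4 oxygen under neutral conditions that do not aromatise the diene.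

Step 9
Reactants: 14 the epoxy aldehyde
Product: 15 (1S,4R,5S,6R)-1-acetoxy-4-(tert-butyldimethylsilyloxy)-5,6-epoxy-2-[(E)-hept-1-enyl]-3-(hydroxymethyl)-6-[(E)-3-(methoxycarbonyl)but-2-enyl]cyclohex-2-ene
Conditions: NaBH4, CeCl3·7H2O, MeOH, −78 °C
Reagents that add atoms: none
Why: Luche 1,2-reduction of the conjugated aldehyde, cold enough to leave the acetate, the epoxide and the enoate alone.

Step 10
Reactants: 15 the epoxy primary alcohol
Product: 16 (1S,4R,5S,6R)-1-acetoxy-4-(tert-butyldimethylsilyloxy)-3-[(tert-butyldimethylsilyloxy)methyl]-5,6-epoxy-2-[(E)-hept-1-enyl]-6-[(E)-3-(methoxycarbonyl)but-2-enyl]cyclohex-2-ene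
Conditions: TBSCl, imidazole, DMF, 0 °C
Reagents that add atoms: tert-butyldimethylsilyl chloride CC(C)(C)[Si](C)(C)Cl
Why: Standard silylation of the primary allylic alcohol, done at once to forestall acetyl migration from the C1 oxygen.

Step 11
Reactants: 16 the bis-silyl epoxy acetate
Product: 17 (1S,4R,5S,6R)-4-(tert-butyldimethylsilyloxy)-3-[(tert-butyldimethylsilyloxy)methyl]-5,6-epoxy-2-[(E)-hept-1-enyl]-6-[(E)-3-(methoxycarbonyl)but-2-enyl]cyclohex-2-en-1-ol
Conditions: K2CO3 (0.5 equiv), MeOH, 0 °C → rt
Reagents that add atoms: none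
Why: Base-catalysed transesterification (methanolysis of the acetate) frees the C1 alcohol, the methyl enoate exchanging only with itself and Payne migration being disfavoured because it would need attack at quaternary C6.

Step 12
Reactants: 17 the epoxy alcohol methyl ester
Product: 18 (E)-4-[(1S,4R,5S,6R)-4-(tert-butyldimethylsilyloxy)-3-[(tert-butyldimethylsilyloxy)methyl]-5,6-epoxy-2-[(E)-hept-1-enyl]-1-hydroxycyclohex-2-en-6-yl]-2-methylbut-2-enoic acid
Conditions: Me3SnOH (8 equiv), ClCH2CH2Cl, 70 °C; aq KHSO4 wash
Reagents that add atoms: trimethyltin hydroxide C[Sn](C)(C)O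
Why: Ester hydrolysis with trimethyltin hydroxide, a neutral hydroxide-transfer reagent for methyl esters, should spare the epoxide and the silyl ethers, and is placed before the oxidation because the epoxy enone is base-sensitive.

Step 13
Reactants: 18 the hydroxy acid
Product: 19 (E)-4-[(4R,5S,6S)-4-(tert-butyldimethylsilyloxy)-3-[(tert-butyldimethylsilyloxy)methyl]-5,6-epoxy-2-[(E)-hept-1-enyl]-1-oxocyclohex-2-en-6-yl]-2-methylbut-2-enoic acid
Conditions: Dess–Martin periodinane, NaHCO3, CH2Cl2, 0 °C → rt
Reagents that add atoms: none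
Why: Dess–Martin oxidation of the secondary allylic alcohol gives the C1 enone under buffered, non-enolising conditions, removing the transient C1 centre and leaving C4, C5 and C6 untouched.

Step 14
Reactants: 19 the bis-silyl keto acid
Product: 20 (E)-4-[(4R,5S,6S)-5,6-epoxy-2-[(E)-hept-1-enyl]-4-hydroxy-3-(hydroxymethyl)-1-oxocyclohex-2-en-6-yl]-2-methylbut-2-enoic acid (CNP0332048.4)
Conditions: HF·pyridine, pyridine, THF, 0 °C → rt
Reagents that add atoms: none
Why: Fluoride-mediated desilylation with buffered HF·pyridine cleaves the primary and the secondary silyl ether without base, to which the γ-hydroxy epoxy enone is sensitive.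

**Compound list**

1 | (E)-oct-2-enal | CCCCC/C=C/C=O | starting material
2 | (E)-1,1-dibromonona-1,3-diene | CCCCC/C=C/C=C(Br)Br | intermediate
3 | lithium (E)-non-3-en-1-yn-1-ide | CCCCC/C=C/C#C[Li] | intermediate (not isolated)
4 | (E)-dec-4-en-2-ynal | CCCCC/C=C/C#CC=O | intermediate
5 | (but-3-en-1-yl)triphenylphosphonium bromide | C=CCC[P+](c1ccccc1)(c1ccccc1)c1ccccc1.[Br-] | starting material
6 | (but-3-en-1-ylidene)triphenylphosphorane | C=CCC=P(c1ccccc1)(c1ccccc1)c1ccccc1 | intermediate (not isolated)
7 | 2-(triphenylphosphoranylidene)pent-4-enal | C=CCC(C=O)=P(c1ccccc1)(c1ccccc1)c1ccccc1 | intermediate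
8 | (tert-butyldimethylsilyloxy)acetaldehyde | O=CCO[Si](C)(C)C(C)(C)C | starting material
9 | (E)-2-allyl-4-(tert-butyldimethylsilyloxy)but-2-enal | O=C/C(CC=C)=C/CO[Si](C)(C)C(C)(C)C | intermediate
10 | methyl methacrylate | C=C(C)C(=O)OC | starting material
11 | methyl (2E,5E)-5-formyl-2-methyl-7-(tert-butyldimethylsilyloxy)hepta-2,5-dienoate | O=C/C(C/C=C(\C)C(=O)OC)=C/CO[Si](C)(C)C(C)(C)C | intermediate
12 | methyl (2E,6E)-5-[(E)-acetoxymethylidene]-7-(tert-butyldimethylsilyloxy)-2-methylhepta-2,6-dienoate | CC(=O)O/C=C(/C=C/O[Si](C)(C)C(C)(C)C)C/C=C(\C)C(=O)OC | intermediate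
13 | (1R,4S)-1-acetoxy-4-(tert-butyldimethylsilyloxy)-3-formyl-2-[(E)-hept-1-enyl]-6-[(E)-3-(methoxycarbonyl)but-2-enyl]cyclohexa-2,5-diene | CCCCC/C=C/C1=C(C=O)[C@@H](O[Si](C)(C)C(C)(C)C)C=C(C/C=C(\C)C(=O)OC)[C@H]1OC(C)=O | intermediate
14 | (1S,4R,5S,6R)-5,6-epoxy aldehyde from 13 | CCCCC/C=C/C1=C(C=O)[C@@H](O[Si](C)(C)C(C)(C)C)[C@@H]2O[C@]2(C/C=C(\C)C(=O)OC)[C@H]1OC(C)=O | intermediate
15 | (1S,4R,5S,6R)-epoxy acetate with 3-(hydroxymethyl) | CCCCC/C=C/C1=C(CO)[C@@H](O[Si](C)(C)C(C)(C)C)[C@@H]2O[C@]2(C/C=C(\C)C(=O)OC)[C@H]1OC(C)=O | intermediate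
16 | (1S,4R,5S,6R)-bis-silyl epoxy acetate | CCCCC/C=C/C1=C(CO[Si](C)(C)C(C)(C)C)[C@@H](O[Si](C)(C)C(C)(C)C)[C@@H]2O[C@]2(C/C=C(\C)C(=O)OC)[C@H]1OC(C)=O | intermediate
17 | (1S,4R,5S,6R)-bis-silyl epoxy C1 alcohol, methyl ester | CCCCC/C=C/C1=C(CO[Si](C)(C)C(C)(C)C)[C@@H](O[Si](C)(C)C(C)(C)C)[C@@H]2O[C@]2(C/C=C(\C)C(=O)OC)[C@H]1O | intermediate
18 | (1S,4R,5S,6R)-bis-silyl epoxy C1 alcohol, carboxylic acid | CCCCC/C=C/C1=C(CO[Si](C)(C)C(C)(C)C)[C@@H](O[Si](C)(C)C(C)(C)C)[C@@H]2O[C@]2(C/C=C(\C)C(=O)O)[C@H]1O | intermediate
19 | (4R,5S,6S)-bis-silyl epoxy enone, carboxylic acid | CCCCC/C=C/C1=C(CO[Si](C)(C)C(C)(C)C)[C@@H](O[Si](C)(C)C(C)(C)C)[C@@H]2O[C@]2(C/C=C(\C)C(=O)O)C1=O | intermediate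
20 | (E)-4-[(4R,5S,6S)-5,6-epoxy-2-[(E)-hept-1-enyl]-4-hydroxy-3-(hydroxymethyl)-1-oxocyclohex-2-en-6-yl]-2-methylbut-2-enoic acid | CCCCC/C=C/C1=C(CO)[C@@H](O)[C@@H]2O[C@]2(C/C=C(\C)C(=O)O)C1=O | target

**Step count**

Total: 14 steps. Longest linear sequence: 12 steps (steps 3–14 from 5); the ynal branch (steps 1–2) joins at step 7.

**Steps most likely to fail**

1. Step 7 (Diels–Alder). What may go wrong:
   - addition of the silyl dienol ether to the Lewis-acid-bound formyl group (Mukaiyama aldol or hetero-Diels–Alder) instead of to the alkyne;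
   - acid-induced loss of the silyl enol ether;
   - insufficient discrimination between the enantiomeric approach geometries;
   - elimination from the adduct with aromatisation.

   Fallback: from 12 and 4 the cycloaddition is run thermally without catalyst (toluene, 45 °C, BHT, base-washed glassware), where ynals add through the triple bond. This should give the racemate, that is 13 together with the enantiomeric adduct F1. The mixture is carried through steps 8 and 9 unchanged, giving 14 with the enantiomeric epoxy aldehyde F2, then 15 with the enantiomeric epoxy alcohol F3. Preparative HPLC on a polysaccharide chiral stationary phase separates 15 from F3, and the route is rejoined at 15.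

2. Step 6 (dienol acetate). What may go wrong: amine-mediated migration of the skipped side-chain alkene into conjugation, incomplete control of the two enol geometries, or slow conversion.

   Fallback: from 11, soft enolisation with TMSOTf/Et3N (Et2O, −78 → 0 °C) silylates the formyl oxygen and removes the only acidified proton, on C4. This should give the (1E,3E)-1-(trimethylsilyloxy)-4-(tert-butyldimethylsilyloxy) diene F4. Cycloaddition with 4 under the conditions of step 7 gives the C1-O-trimethylsilyl adduct F5; regiocontrol then rests on the C6 branch alone (para orientation). Epoxidation as in step 8 gives the trimethylsilyl epoxy aldehyde F6. Luche reduction followed by citric acid in methanol removes the labile trimethylsilyl ether and gives the epoxy diol F7. Selective silylation of the primary hydroxyl (TBSCl 1.05 equiv, imidazole, CH2Cl2, −20 °C) returns to the route at 17.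

3. Step 12 (ester hydrolysis). What may go wrong: slow hydrolysis of the α-branched conjugated ester, with epoxide opening or Payne-type migration on prolonged heating.

   Fallback: from 17, oxidation as in step 13 gives the bis-silyl keto methyl ester F8. Desilylation as in step 14 gives the methyl ester of the target F9. The ester is then hydrolysed last by pig liver esterase (pH 7 phosphate buffer, 10% acetone, rt), arriving at 20.

**Further compounds**

F1 | step 7 | (1S,4R)-enantiomer of adduct 13 | CCCCC/C=C/C1=C(C=O)[C@H](O[Si](C)(C)C(C)(C)C)C=C(C/C=C(\C)C(=O)OC)[C@@H]1OC(C)=O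
F2 | step 7 | (1R,4S,5R,6S)-enantiomer of epoxy aldehyde 14 | CCCCC/C=C/C1=C(C=O)[C@H](O[Si](C)(C)C(C)(C)C)[C@H]2O[C@@]2(C/C=C(\C)C(=O)OC)[C@@H]1OC(C)=O
F3 | step 7 | (1R,4S,5R,6S)-enantiomer of epoxy alcohol 15 | CCCCC/C=C/C1=C(CO)[C@H](O[Si](C)(C)C(C)(C)C)[C@H]2O[C@@]2(C/C=C(\C)C(=O)OC)[C@@H]1OC(C)=O
F4 | step 6 | methyl (2E,6E)-7-(tert-butyldimethylsilyloxy)-2-methyl-5-[(E)-(trimethylsilyloxy)methylidene]hepta-2,6-dienoate | C[Si](C)(C)O/C=C(/C=C/O[Si](C)(C)C(C)(C)C)C/C=C(\C)C(=O)OC
F5 | step 6 | (1R,4S)-4-(tert-butyldimethylsilyloxy)-3-formyl-2-[(E)-hept-1-enyl]-6-[(E)-3-(methoxycarbonyl)but-2-enyl]-1-(trimethylsilyloxy)cyclohexa-2,5-diene | CCCCC/C=C/C1=C(C=O)[C@@H](O[Si](C)(C)C(C)(C)C)C=C(C/C=C(\C)C(=O)OC)[C@H]1O[Si](C)(C)C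
F6 | step 6 | 5,6-epoxide of F5, oxirane trans to both silyloxy groups | CCCCC/C=C/C1=C(C=O)[C@@H](O[Si](C)(C)C(C)(C)C)[C@@H]2O[C@]2(C/C=C(\C)C(=O)OC)[C@H]1O[Si](C)(C)C
F7 | step 6 | (1S,4R,5S,6R)-4-(tert-butyldimethylsilyloxy)-5,6-epoxy-2-[(E)-hept-1-enyl]-3-(hydroxymethyl)-6-[(E)-3-(methoxycarbonyl)but-2-enyl]cyclohex-2-en-1-ol | CCCCC/C=C/C1=C(CO)[C@@H](O[Si](C)(C)C(C)(C)C)[C@@H]2O[C@]2(C/C=C(\C)C(=O)OC)[C@H]1O
F8 | step 12 | methyl ester of 19 (bis-silyl epoxy enone) | CCCCC/C=C/C1=C(CO[Si](C)(C)C(C)(C)C)[C@@H](O[Si](C)(C)C(C)(C)C)[C@@H]2O[C@]2(C/C=C(\C)C(=O)OC)C1=O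
F9 | step 12 | methyl ester of 20 | CCCCC/C=C/C1=C(CO)[C@@H](O)[C@@H]2O[C@]2(C/C=C(\C)C(=O)OC)C1=O
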